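## Retrosynthetic overview

- The two ring-A silyl ethers come off last. The Z-allylic alcohol arm is an alkyne reduced syn, attached by Sonogashira coupling at an aryl iodide. The prenyl arm comes from Stille coupling at the neighbouring aryl bromide.
- The C4 carbonyl is traced back to the CH2 group of an (S)-flavan. C4 is benzylic to ring A and sits ortho to O1, ortho to the C5 oxygen and para to the C7 oxygen, so hydride is abstracted there in preference to C2.
- Ring C is cut at O1–C2 and C3–C4. C2 and C3 are the two alkene carbons of a ring-B styrene, and O1, C8a, C4a and C4 make up an ortho-quinone methide of ring A. This match of the benzopyran with a styrene plus a methide is the feature the plan rests on.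
- The methide comes from a 2-hydroxybenzyl alcohol (two steps from 2,4,6-trihydroxybenzaldehyde). The styrene comes from 3-bromo-4-hydroxybenzaldehyde by iodination, methylation and Wittig methylenation.
- Ring order: rings A and B are bought; ring C is the only ring formed, in the cycloaddition, which also sets C2.

Key step: step 6

Assumption: the sense of induction of the chiral acid cannot be predicted for a methide without a substituent, so whichever catalyst enantiomer furnishes the (S)-flavan is the one used; compound 10 is carried on as a mixture of C4 epimers.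

## Route

Step 1
Reactants: 1 2,4,6-trihydroxybenzaldehyde
Product: 2 2,4-bis(tert-butyldimethylsilyloxy)-6-hydroxybenzaldehyde
Conditions: TBSCl (2.1 equiv), imidazole, CH2Cl2, 0 °C
Reagents that add atoms: tert-butyldimethylsilyl chloride, CC(C)(C)[Si](C)(C)Cl
Why: Phenol silylation stops at the bis-ether because the remaining ortho hydroxyl is locked in a hydrogen bond to the formyl oxygen and is the least nucleophilic of the three.

Step 2
Reactants: 2 2,4-bis(tert-butyldimethylsilyloxy)-6-hydroxybenzaldehyde
Product: 3 2-(hydroxymethyl)-3,5-bis(tert-butyldimethylsilyloxy)phenol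
Conditions: NaBH4, THF/MeOH, −10 °C; pH 7 phosphate buffer; used crude at once
Reagents that add atoms: none
Why: Borohydride reduction of the aryl aldehyde, where low temperature, short contact and a neutral quench keep the aryl silyl groups from migrating to the new alkoxide and keep the electron-rich 2-hydroxybenzyl alcohol from ionising before use.

Step 3
Reactants: 4 3-bromo-4-hydroxybenzaldehyde
Product: 5 3-bromo-4-hydroxy-5-iodobenzaldehyde
Conditions: NIS, AcOH, rt
Reagents that add atoms: N-iodosuccinimide, O=C1CCC(=O)N1I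
Why: Electrophilic aromatic iodination goes to the only free position ortho to the phenol hydroxyl, since the other ortho position holds bromine and the para position holds the formyl group.

Step 4
Reactants: 5 3-bromo-4-hydroxy-5-iodobenzaldehyde
Product: 6 3-bromo-5-iodo-4-methoxybenzaldehyde
Conditions: MeI, K2CO3, DMF, rt
Reagents that add atoms: iodomethane, CI
Why: Williamson ether synthesis on an acidic 2,6-dihalophenol, whose carbonate-generated phenoxide is reached by the small electrophile despite the two flanking halogens.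

Step 5
Reactants: 6 3-bromo-5-iodo-4-methoxybenzaldehyde
Product: 7 1-bromo-5-ethenyl-3-iodo-2-methoxybenzene
Conditions: Ph3PCH3Br, KOtBu, THF, 0 °C to rt
Reagents that add atoms: methyltriphenylphosphonium bromide, C[P+](c1ccccc1)(c1ccccc1)c1ccccc1.[Br-]
Why: Wittig methylenation of a non-enolisable aryl aldehyde with the unstabilised ylide, which leaves both aryl halides untouched.

Step 6
Reactants: 3 2-(hydroxymethyl)-3,5-bis(tert-butyldimethylsilyloxy)phenol; 7 1-bromo-5-ethenyl-3-iodo-2-methoxybenzene
Product: 9 (2S)-2-(3-bromo-5-iodo-4-methoxyphenyl)-5,7-bis(tert-butyldimethylsilyloxy)chromane, via ortho-quinone methide 8 (not isolated)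
Conditions: 3,3'-bis(2,4,6-triisopropylphenyl)-BINOL N-triflylphosphoramide (10 mol%, using the enantiomer that gives (S)-9), 7 (3 equiv), 3 added slowly over 6 h, toluene, 4 Å MS, −20 °C to 0 °C
Reagents that add atoms: none
Why: Proposed new method: the acid dehydrates 3 to the ortho-quinone methide 8 and stays bound to its carbonyl oxygen, the CH2 carbon of styrene 7 attacks the unsubstituted methide carbon (C3–C4), and the benzylic cation growing at C2 is trapped by the phenol oxygen inside the chiral ion pair (O1–C2), that is an asynchronous inverse-demand oxa-[4+2] cycloaddition. The closest known reaction type is the cycloaddition of styrenes with ortho-quinone methides made from 2-hydroxybenzhydryl alcohols under chiral phosphoric acid or N-triflylphosphoramide catalysis; not yet shown are a methide carbon without a substituent, so that the styrene face is the only prochiral element, and a styrene carrying two halogens. Ring C is closed by intermolecular annulation, the C–C bond first and the six-membered ring then shut by C–O bond formation at the cation. The single new stereocentre C2 is set by the catalyst alone (the N-triflyl amide is taken because the styrene has no hydrogen-bond donor, so only the electrophile can be activated): its anion, hydrogen-bonded to the ring-A oxygen, holds the cation in one orientation while O1 closes, and the catalyst enantiomer is chosen to give (S). Regioselectivity (aryl at C2) follows from the styrene polarity, since positive charge can build up only at the aryl-bearing carbon. Chemoselectivity over Friedel–Crafts self-alkylation of ring A is secured by the two bulky silyl ethers flanking its free positions together with slow addition of 3 into excess 7, and the electron-poor ring B keeps the new C2–O bond from ionising, so the product should not racemise under the acid.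

Step 7
Reactants: 9 (2S)-2-(3-bromo-5-iodo-4-methoxyphenyl)-5,7-bis(tert-butyldimethylsilyloxy)chromane
Product: 10 (2S)-2-(3-bromo-5-iodo-4-methoxyphenyl)-5,7-bis(tert-butyldimethylsilyloxy)chroman-4-ol (mixture of C4 epimers)
Conditions: DDQ (1.2 equiv), CH2Cl2/H2O (10:1), 0 °C
Reagents that add atoms: water, O
Why: Benzylic oxidation by hydride abstraction with DDQ, as established for C4 of 5,7-dioxygenated flavans: the C4 cation is stabilised by O1, the C5 oxygen and the C7 oxygen and is trapped by water, whereas C2–H next to the halogenated ring B is far less hydridic; the new C4 centre is not controlled and is erased in step 8.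

Step 8
Reactants: 10 (2S)-2-(3-bromo-5-iodo-4-methoxyphenyl)-5,7-bis(tert-butyldimethylsilyloxy)chroman-4-ol
Product: 11 (2S)-2-(3-bromo-5-iodo-4-methoxyphenyl)-5,7-bis(tert-butyldimethylsilyloxy)chroman-4-one
Conditions: Dess–Martin periodinane, NaHCO3, CH2Cl2, 0 °C to rt
Reagents that add atoms: none
Why: Dess–Martin oxidation of the secondary benzylic alcohol under buffered, non-basic conditions, so C2 cannot epimerise by ring opening.

Step 9
Reactants: 11 (2S)-2-(3-bromo-5-iodo-4-methoxyphenyl)-5,7-bis(tert-butyldimethylsilyloxy)chroman-4-one; 12 2-methylbut-3-yn-2-ol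
Product: 13 (2S)-2-[3-bromo-5-(3-hydroxy-3-methylbut-1-yn-1-yl)-4-methoxyphenyl]-5,7-bis(tert-butyldimethylsilyloxy)chroman-4-one
Conditions: PdCl2(PPh3)2 (3 mol%), CuI (copper monoiodide, 5 mol%), Et3N, THF, rt
Reagents that add atoms: none
Why: Sonogashira coupling, in which oxidative addition into C–I is much faster than into C–Br at room temperature, so only the iodide is exchanged and the mild amine leaves the silyl ethers and C2 alone.

Step 10
Reactants: 13 (2S)-2-[3-bromo-5-(3-hydroxy-3-methylbut-1-yn-1-yl)-4-methoxyphenyl]-5,7-bis(tert-butyldimethylsilyloxy)chroman-4-one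
Product: 14 (2S)-2-[3-(3-hydroxy-3-methylbut-1-yn-1-yl)-4-methoxy-5-(3-methylbut-2-en-1-yl)phenyl]-5,7-bis(tert-butyldimethylsilyloxy)chroman-4-one
Conditions: tributyl(3-methylbut-2-en-1-yl)stannane (1.5 equiv), Pd(PPh3)4 (5 mol%), degassed toluene, 100 °C
Reagents that add atoms: tributyl(3-methylbut-2-en-1-yl)stannane, CC(C)=CC[Sn](CCCC)(CCCC)CCCC
Why: Stille coupling of the aryl bromide under neutral conditions, where the allyl–palladium intermediate equilibrates to its less hindered primary terminus before reductive elimination and so gives the linear prenyl arene, and no base is present that could open ring C.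

Step 11
Reactants: 14 (2S)-2-[3-(3-hydroxy-3-methylbut-1-yn-1-yl)-4-methoxy-5-(3-methylbut-2-en-1-yl)phenyl]-5,7-bis(tert-butyldimethylsilyloxy)chroman-4-one
Product: 15 (2S)-2-[3-[(1Z)-3-hydroxy-3-methylbut-1-en-1-yl]-4-methoxy-5-(3-methylbut-2-en-1-yl)phenyl]-5,7-bis(tert-butyldimethylsilyloxy)chroman-4-one
Conditions: H2 (1 atm), Pd/CaCO3 poisoned with Pb(OAc)2 (Lindlar catalyst), quinoline, EtOAc, rt, stopped after one equivalent of H2
Reagents that add atoms: none
Why: Lindlar semihydrogenation delivers both hydrogens from the catalyst surface to the same face of the alkyne, which sets the Z alkene, while the poisoned catalyst leaves the trisubstituted prenyl alkene, the aryl ketone and the benzylic C2–O bond untouched.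

Step 12
Reactants: 15 (2S)-2-[3-[(1Z)-3-hydroxy-3-methylbut-1-en-1-yl]-4-methoxy-5-(3-methylbut-2-en-1-yl)phenyl]-5,7-bis(tert-butyldimethylsilyloxy)chroman-4-one
Product: 16 (2S)-5,7-dihydroxy-2-[3-[(1Z)-3-hydroxy-3-methylbut-1-en-1-yl]-4-methoxy-5-(3-methylbut-2-en-1-yl)phenyl]chroman-4-one (CNP0223123.2)
Conditions: TBAF (2.5 equiv), AcOH (2.5 equiv), THF, 0 °C
Reagents that add atoms: none
Why: Fluoride desilylation of the two aryl silyl ethers, buffered so that each phenoxide is protonated as it forms and no retro-oxa-Michael opening racemises C2, and free of strong acid so the tertiary Z-allylic alcohol is spared.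

## Compound list

1 | 2,4,6-trihydroxybenzaldehyde | O=Cc1c(O)cc(O)cc1O | starting material
2 | 2,4-bis(tert-butyldimethylsilyloxy)-6-hydroxybenzaldehyde | O=Cc1c(O)cc(O[Si](C)(C)C(C)(C)C)cc1O[Si](C)(C)C(C)(C)C | intermediate
3 | 2-(hydroxymethyl)-3,5-bis(tert-butyldimethylsilyloxy)phenol | OCc1c(O)cc(O[Si](C)(C)C(C)(C)C)cc1O[Si](C)(C)C(C)(C)C | intermediate
4 | 3-bromo-4-hydroxybenzaldehyde | O=Cc1ccc(O)c(Br)c1 | starting material
5 | 3-bromo-4-hydroxy-5-iodobenzaldehyde | O=Cc1cc(Br)c(O)c(I)c1 | intermediate
6 | 3-bromo-5-iodo-4-methoxybenzaldehyde | COc1c(Br)cc(C=O)cc1I | intermediate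
7 | 1-bromo-5-ethenyl-3-iodo-2-methoxybenzene | C=Cc1cc(Br)c(OC)c(I)c1 | intermediate
8 | 3,5-bis(tert-butyldimethylsilyloxy)-6-methylidenecyclohexa-2,4-dien-1-one (ortho-quinone methide) | C=C1C(=O)C=C(O[Si](C)(C)C(C)(C)C)C=C1O[Si](C)(C)C(C)(C)C | intermediate
9 | (2S)-2-(3-bromo-5-iodo-4-methoxyphenyl)-5,7-bis(tert-butyldimethylsilyloxy)chromane | COc1c(I)cc([C@@H]2CCc3c(O[Si](C)(C)C(C)(C)C)cc(O[Si](C)(C)C(C)(C)C)cc3O2)cc1Br | intermediate
10 | (2S)-2-(3-bromo-5-iodo-4-methoxyphenyl)-5,7-bis(tert-butyldimethylsilyloxy)chroman-4-ol, C4 epimers | COc1c(I)cc([C@@H]2CC(O)c3c(O[Si](C)(C)C(C)(C)C)cc(O[Si](C)(C)C(C)(C)C)cc3O2)cc1Br | intermediate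
11 | (2S)-2-(3-bromo-5-iodo-4-methoxyphenyl)-5,7-bis(tert-butyldimethylsilyloxy)chroman-4-one | COc1c(I)cc([C@@H]2CC(=O)c3c(O[Si](C)(C)C(C)(C)C)cc(O[Si](C)(C)C(C)(C)C)cc3O2)cc1Br | intermediate
12 | 2-methylbut-3-yn-2-ol | CC(C)(O)C#C | starting material
13 | (2S)-2-[3-bromo-5-(3-hydroxy-3-methylbut-1-yn-1-yl)-4-methoxyphenyl]-5,7-bis(tert-butyldimethylsilyloxy)chroman-4-one | COc1c(C#CC(C)(C)O)cc([C@@H]2CC(=O)c3c(O[Si](C)(C)C(C)(C)C)cc(O[Si](C)(C)C(C)(C)C)cc3O2)cc1Br | intermediate
14 | (2S)-2-[3-(3-hydroxy-3-methylbut-1-yn-1-yl)-4-methoxy-5-(3-methylbut-2-en-1-yl)phenyl]-5,7-bis(tert-butyldimethylsilyloxy)chroman-4-one | COc1c(C#CC(C)(C)O)cc([C@@H]2CC(=O)c3c(O[Si](C)(C)C(C)(C)C)cc(O[Si](C)(C)C(C)(C)C)cc3O2)cc1CC=C(C)C | intermediate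
15 | (2S)-2-[3-[(1Z)-3-hydroxy-3-methylbut-1-en-1-yl]-4-methoxy-5-(3-methylbut-2-en-1-yl)phenyl]-5,7-bis(tert-butyldimethylsilyloxy)chroman-4-one | COc1c(/C=C\C(C)(C)O)cc([C@@H]2CC(=O)c3c(O[Si](C)(C)C(C)(C)C)cc(O[Si](C)(C)C(C)(C)C)cc3O2)cc1CC=C(C)C | intermediate
16 | (2S)-5,7-dihydroxy-2-[3-[(1Z)-3-hydroxy-3-methylbut-1-en-1-yl]-4-methoxy-5-(3-methylbut-2-en-1-yl)phenyl]chroman-4-one | COc1c(/C=C\C(C)(C)O)cc([C@@H]2CC(=O)c3c(O)cc(O)cc3O2)cc1CC=C(C)C | target

## Step count and risks

Total step count: 12. Longest linear sequence: 10 steps (from 4 through steps 3 to 12).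

**Step 6 (proposed new method).** The chiral acid may discriminate poorly between the two faces at C2. The methide may also alkylate ring A of its own precursor or of the product faster than it adds to the deactivated styrene.

The fallback uses known chemistry, sets out from 6 and 3 and comes back at 9:
- Aldehyde 6 takes up MeMgBr in THF at −78 °C to give racemic 1-(3-bromo-5-iodo-4-methoxyphenyl)ethan-1-ol F1.
- Dess–Martin oxidation gives 1-(3-bromo-5-iodo-4-methoxyphenyl)ethan-1-one F2.
- TMSOTf and Et3N in CH2Cl2 at 0 °C give the silyl enol ether [1-(3-bromo-5-iodo-4-methoxyphenyl)ethenyl]oxy(trimethyl)silane F3.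
- Alcohol 3 and F3 are warmed in toluene over 4 Å MS. Compound 3 loses water to methide 8, which adds to the electron-rich enol ether in a thermal hetero-Diels–Alder reaction to give racemic 2-(3-bromo-5-iodo-4-methoxyphenyl)-5,7-bis(tert-butyldimethylsilyloxy)-2-(trimethylsilyloxy)chromane F4.
- Citric acid in wet THF cleaves the silyl ketal to the open ketone 1-(3-bromo-5-iodo-4-methoxyphenyl)-3-[2-hydroxy-4,6-bis(tert-butyldimethylsilyloxy)phenyl]propan-1-one F5.
- Corey–Bakshi–Shibata reduction with (S)-2-methyl-CBS-oxazaborolidine and excess BH3·SMe2 in THF at −20 °C gives (1R)-1-(3-bromo-5-iodo-4-methoxyphenyl)-3-[2-hydroxy-4,6-bis(tert-butyldimethylsilyloxy)phenyl]propan-1-ol F6.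
- Mitsunobu etherification (PPh3, diisopropyl azodicarboxylate, THF, 0 °C) closes O1–C2 with inversion at the carbinol carbon. The electron-poor aryl group disfavours ionisation, so clean inversion to (S)-9 is expected.

**Step 7.** The C4 cation may lose a proton to the flav-3-ene, which would then lose hydride from C2 and aromatise, erasing the stereocentre. Hydride abstraction from the silyl-ether-bearing ring may also be sluggish.

The fallback brings the C4 oxygen in at the aldehyde oxidation level instead of by C–H oxidation; it sets out from 2 and 7 and comes back at 10: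
- Aldehyde 2 is converted in the flask with trimethyl orthoformate into its acetal 2-(dimethoxymethyl)-3,5-bis(tert-butyldimethylsilyloxy)phenol F7.
- The chiral acid of step 6, in the handedness selected for (2S)-F9, ionises F7, with loss of methanol, to the methoxy-substituted methide 3,5-bis(tert-butyldimethylsilyloxy)-6-(methoxymethylidene)cyclohexa-2,4-dien-1-one F8.
- F8 adds to 7 in the same way as 8 to give (2S)-2-(3-bromo-5-iodo-4-methoxyphenyl)-5,7-bis(tert-butyldimethylsilyloxy)-4-methoxychromane F9 as C4 epimers.
- PPTS in wet THF exchanges the C4 methoxy group for hydroxyl through the same three-oxygen-stabilised cation and delivers 10.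
- The C2 selectivity with this substituted methide would have to be confirmed anew; C4 needs no control.

**Step 10.** The prenyl group may be transferred through its tertiary terminus (reverse-prenyl isomer). Oxidative addition into the hindered ortho-methoxy aryl bromide may also be slow, and long heating can erode C2 by ring opening.

The fallback replaces the direct prenyl transfer by allylation and olefin exchange; it sets out from 13 and comes back at 14:
- Allyltributylstannane and Pd(PPh3)4 in toluene at 90 °C, where the regiochemical question does not arise, give (2S)-2-[3-(3-hydroxy-3-methylbut-1-yn-1-yl)-4-methoxy-5-(prop-2-en-1-yl)phenyl]-5,7-bis(tert-butyldimethylsilyloxy)chroman-4-one F10.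
- Cross-metathesis with 2-methyl-2-butene, using the second-generation Grubbs catalyst RuCl2(=CHPh)(H2IMes)(PCy3) in CH2Cl2 at 40 °C, turns the allyl group into the prenyl group of 14.
- The internal alkyne is shielded by its quaternary carbinol carbon and the ortho-disubstituted arene and is expected to stay out of the metathesis.

## Further compounds

F1 | step 6 | 1-(3-bromo-5-iodo-4-methoxyphenyl)ethan-1-ol (racemic) | COc1c(Br)cc(C(C)O)cc1I
F2 | step 6 | 1-(3-bromo-5-iodo-4-methoxyphenyl)ethan-1-one | COc1c(Br)cc(C(C)=O)cc1I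
F3 | step 6 | [1-(3-bromo-5-iodo-4-methoxyphenyl)ethenyl]oxy(trimethyl)silane | COc1c(Br)cc(C(=C)O[Si](C)(C)C)cc1I
F4 | step 6 | 2-(3-bromo-5-iodo-4-methoxyphenyl)-5,7-bis(tert-butyldimethylsilyloxy)-2-(trimethylsilyloxy)chromane (racemic) | COc1c(Br)cc(C2(O[Si](C)(C)C)CCc3c(O[Si](C)(C)C(C)(C)C)cc(O[Si](C)(C)C(C)(C)C)cc3O2)cc1I
F5 | step 6 | 1-(3-bromo-5-iodo-4-methoxyphenyl)-3-[2-hydroxy-4,6-bis(tert-butyldimethylsilyloxy)phenyl]propan-1-one | COc1c(Br)cc(C(=O)CCc2c(O)cc(O[Si](C)(C)C(C)(C)C)cc2O[Si](C)(C)C(C)(C)C)cc1I
F6 | step 6 | (1R)-1-(3-bromo-5-iodo-4-methoxyphenyl)-3-[2-hydroxy-4,6-bis(tert-butyldimethylsilyloxy)phenyl]propan-1-ol | O[C@H](CCc1c(O)cc(O[Si](C)(C)C(C)(C)C)cc1O[Si](C)(C)C(C)(C)C)c1cc(Br)c(OC)c(I)c1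
F7 | step 7 | 2-(dimethoxymethyl)-3,5-bis(tert-butyldimethylsilyloxy)phenol | COC(OC)c1c(O)cc(O[Si](C)(C)C(C)(C)C)cc1O[Si](C)(C)C(C)(C)C
F8 | step 7 | 3,5-bis(tert-butyldimethylsilyloxy)-6-(methoxymethylidene)cyclohexa-2,4-dien-1-one | COC=C1C(=O)C=C(O[Si](C)(C)C(C)(C)C)C=C1O[Si](C)(C)C(C)(C)C
F9 | step 7 | (2S)-2-(3-bromo-5-iodo-4-methoxyphenyl)-5,7-bis(tert-butyldimethylsilyloxy)-4-methoxychromane, C4 epimers | COc1c(I)cc([C@@H]2CC(OC)c3c(O[Si](C)(C)C(C)(C)C)cc(O[Si](C)(C)C(C)(C)C)cc3O2)cc1Br
F10 | step 10 | (2S)-2-[3-(3-hydroxy-3-methylbut-1-yn-1-yl)-4-methoxy-5-(prop-2-en-1-yl)phenyl]-5,7-bis(tert-butyldimethylsilyloxy)chroman-4-one | COc1c(CC=C)cc([C@@H]2CC(=O)c3c(O[Si](C)(C)C(C)(C)C)cc(O[Si](C)(C)C(C)(C)C)cc3O2)cc1C#CC(C)(C)O
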